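The bonds cut are both at the benzylic carbon C1: the C1–aryl bond to the 3,4,5-trimethoxyphenyl ring (ring A) and the O1–acyl bond to the 3,4-dimethoxybenzoyl group (ring B). Benzylic C1 is bonded to ring A and to the ester oxygen O1, with the ether oxygen O3 in a 1,3-relationship. Hence one operation can add an aryl Grignard reagent to a magnesium-chelated aldehyde, set C1 against the C2 and C3 methyl groups, and esterify the new alkoxide, the sole unprotected oxygen, in the same flask. The precursor is 2,3-syn (2R,3S)-3-(4-methoxybenzyloxy)-2-methylbutanal, made in three steps from (2S,3S)-2,3-dimethyloxirane; one deprotection then gives the target.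

Key step: step 5

Remark: C1–C4 are the carbons of the butyl chain (C1 benzylic), O1 is the ester oxygen on C1 and O3 the oxygen on C3; epoxide 1 is assumed to be bought as the single enantiomer. The given structures were checked and found mutually consistent: the target is (1R,2R,3S), that is 1,2-anti, 2,3-syn.

Step 1
Reactants: 1 (2S,3S)-2,3-dimethyloxirane; 2 vinylmagnesium bromide
Product: 4 (2S,3S)-3-methylpent-4-en-2-ol, via bromomagnesium (2S,3S)-3-methylpent-4-en-2-olate 3 (not isolated)
Conditions: CuI (10 mol%), THF, -30 → 0 °C; then sat. aq. NH4Cl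
Reagents that add atoms: none
Why: Copper-catalysed SN2 opening of an epoxide by a vinyl Grignard reagent proceeds with inversion at the attacked carbon; because 1 is C2-symmetric both ring carbons are equivalent, so one regio- and stereoisomer should form, with the attacked carbon becoming the methyl-bearing (3S) centre and the untouched carbon the (2S) carbinol centre (2,3-syn).

Step 2
Reactants: 4 (2S,3S)-3-methylpent-4-en-2-ol
Product: 6 1-methoxy-4-({[(2S,3S)-3-methylpent-4-en-2-yl]oxy}methyl)benzene, via sodium (2S,3S)-3-methylpent-4-en-2-olate 5 (not isolated)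
Conditions: NaH (1.3 equiv), THF–DMF (3:1), 0 °C; then 4-methoxybenzyl chloride (1.2 equiv), 0 °C → rt
Reagents that add atoms: 4-methoxybenzyl chloride, COc1ccc(CCl)cc1; sodium hydride, [Na+].[H-] (its sodium is found only in intermediate 5)
Why: Williamson ether synthesis on a simple secondary alkoxide touches no stereocentre, and the 4-methoxybenzyl ether is chosen because its oxygen stays Lewis basic enough to chelate magnesium and it is later removed oxidatively, whereas a benzyl ether would require hydrogenolysis that endangers the benzylic C1–O1 ester bond.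

Step 3
Reactants: 6 1-methoxy-4-({[(2S,3S)-3-methylpent-4-en-2-yl]oxy}methyl)benzene
Product: 8 (2R,3S)-3-[(4-methoxybenzyl)oxy]-2-methylbutanal, via ozonide 3-{(2R,3S)-3-[(4-methoxybenzyl)oxy]butan-2-yl}-1,2,4-trioxolane 7 (not isolated)
Conditions: O3, CH2Cl2, -78 °C (Sudan Red 7B end-point); then PPh3 (1.2 equiv), -78 °C → rt; short silica plug, used at once
Reagents that add atoms: ozone, O=[O+][O-]
Why: Ozonolysis with reductive work-up (Criegee mechanism) cleaves the terminal alkene to the aldehyde and formaldehyde, the anisyl ring being spared by stopping at the indicator end-point at -78 °C and the C2 stereocentre being kept by the neutral phosphine reduction and immediate use.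

Step 4
Reactants: 9 5-bromo-1,2,3-trimethoxybenzene
Product: 10 3,4,5-trimethoxyphenylmagnesium bromide (titrated solution, ca. 1 M in THF)
Conditions: Mg turnings (1.3 equiv), I2 (cat.), THF, 40 °C
Reagents that add atoms: magnesium, [Mg]
Why: Grignard reagent formation by insertion of magnesium into the aryl C–Br bond is routine for this bromide, and a concentrated solution is made so that little donor solvent is carried into the chelation step.

Step 5
Reactants: 8 (2R,3S)-3-[(4-methoxybenzyl)oxy]-2-methylbutanal; 10 3,4,5-trimethoxyphenylmagnesium bromide; 11 3,4-dimethoxybenzoyl chloride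
Product: 13 (1R,2R,3S)-3-[(4-methoxybenzyl)oxy]-2-methyl-1-(3,4,5-trimethoxyphenyl)butyl 3,4-dimethoxybenzoate, via bromomagnesium (1R,2R,3S)-3-[(4-methoxybenzyl)oxy]-2-methyl-1-(3,4,5-trimethoxyphenyl)butan-1-olate 12 (not isolated)
Conditions: MgBr2·OEt2 (3 equiv), CH2Cl2, -20 → -78 °C; 10 (1.15 equiv), -78 °C; then 11 (1.6 equiv), DMAP (0.2 equiv), -78 → 0 °C; aq. NaHCO3
Reagents that add atoms: none
Why: MgBr2 ties the aldehyde oxygen and the ether oxygen O3 of 8 into a six-membered chelate in weakly coordinating CH2Cl2, the aryl group of 10 adds to the activated C1, and the bromomagnesium alkoxide 12 then attacks acyl chloride 11 by addition–elimination (DMAP as acyl-transfer catalyst) before any work-up. The closest known reaction type is the chelation-controlled (Cram-chelate) Grignard addition to β-alkoxy α-methyl aldehydes, joined to the familiar acyl chloride quench of a magnesium alkoxide. No ring is closed; the step forms the C1–C(aryl) and O1–C(acyl) bonds. The single new stereocentre C1 is controlled by the chelate: as 8 is 2,3-syn, the methyl groups on C2 and C3 are cis on the chelate ring and shield the same side, so ring A should enter from the other side and give the 1,2-anti, 1,3-anti arrangement, which is (1R). The step needs facial selectivity at C1, secured by the chelating 4-methoxybenzyl ether and by α- and β-substituents that reinforce each other, and chemoselective acylation of O1, secured because the alkoxide is the only unprotected oxygen and only a small excess of 10 remains to consume 11. Because esterification precedes protonation, the diol stage is bypassed altogether, which removes the problem of telling two secondary hydroxyl groups apart.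

Step 6
Reactants: 13 (1R,2R,3S)-3-[(4-methoxybenzyl)oxy]-2-methyl-1-(3,4,5-trimethoxyphenyl)butyl 3,4-dimethoxybenzoate
Product: 14 (1R,2R,3S)-3-hydroxy-2-methyl-1-(3,4,5-trimethoxyphenyl)butyl 3,4-dimethoxybenzoate
Conditions: DDQ (1.3 equiv), CH2Cl2–pH 7 phosphate buffer (10:1), 0 °C → rt
Reagents that add atoms: none
Why: Oxidative cleavage of a 4-methoxybenzyl ether by DDQ (hydride abstraction from the electron-rich benzylic ether, then hydrolysis of the oxocarbenium ion) should free O3 under buffered neutral conditions, under which the C1 ester, whose benzylic C–H is deactivated by the acyloxy group, is neither oxidised nor moved to O3 and no stereocentre is touched.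

Compound list
1 | (2S,3S)-2,3-dimethyloxirane | C[C@@H]1O[C@H]1C | starting material
2 | vinylmagnesium bromide | C=C[Mg]Br | starting material
3 | bromomagnesium (2S,3S)-3-methylpent-4-en-2-olate | C=C[C@H](C)[C@H](C)O[Mg]Br | intermediate (not isolated)
4 | (2S,3S)-3-methylpent-4-en-2-ol | C=C[C@H](C)[C@H](C)O | intermediate
5 | sodium (2S,3S)-3-methylpent-4-en-2-olate | C=C[C@H](C)[C@H](C)[O-].[Na+] | intermediate (not isolated)
6 | 1-methoxy-4-({[(2S,3S)-3-methylpent-4-en-2-yl]oxy}methyl)benzene | C=C[C@H](C)[C@H](C)OCc1ccc(OC)cc1 | intermediate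
7 | 3-{(2R,3S)-3-[(4-methoxybenzyl)oxy]butan-2-yl}-1,2,4-trioxolane (both epimers at the ring carbon) | O1OC(OC1)[C@H](C)[C@H](C)OCc2ccc(OC)cc2 | intermediate (not isolated)
8 | (2R,3S)-3-[(4-methoxybenzyl)oxy]-2-methylbutanal | O=C[C@H](C)[C@H](C)OCc1ccc(OC)cc1 | intermediate
9 | 5-bromo-1,2,3-trimethoxybenzene | COc1cc(Br)cc(OC)c1OC | starting material
10 | 3,4,5-trimethoxyphenylmagnesium bromide | COc1cc([Mg]Br)cc(OC)c1OC | intermediate
11 | 3,4-dimethoxybenzoyl chloride | COc1ccc(C(=O)Cl)cc1OC | starting material
12 | bromomagnesium (1R,2R,3S)-3-[(4-methoxybenzyl)oxy]-2-methyl-1-(3,4,5-trimethoxyphenyl)butan-1-olate | Br[Mg]O[C@@H](c1cc(OC)c(OC)c(OC)c1)[C@H](C)[C@H](C)OCc2ccc(OC)cc2 | intermediate (not isolated)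
13 | (1R,2R,3S)-3-[(4-methoxybenzyl)oxy]-2-methyl-1-(3,4,5-trimethoxyphenyl)butyl 3,4-dimethoxybenzoate | COc1ccc(C(=O)O[C@@H](c2cc(OC)c(OC)c(OC)c2)[C@H](C)[C@H](C)OCc3ccc(OC)cc3)cc1OC | intermediate
14 | (1R,2R,3S)-3-hydroxy-2-methyl-1-(3,4,5-trimethoxyphenyl)butyl 3,4-dimethoxybenzoate | COc1ccc(C(=O)O[C@@H](c2cc(OC)c(OC)c(OC)c2)[C@H](C)[C@H](C)O)cc1OC | target

Total step count: 6. Longest linear sequence: 5 steps (steps 1, 2, 3, 5, 6); step 4 is a one-step side branch.

Steps most likely to fail

Step 5. THF brought in with 10, or aggregation of the magnesium salts, may loosen the O,O-chelate so that facial selectivity at C1 erodes, and the chelated alkoxide may be acylated only sluggishly. The fallback sets out from aldehyde 8 and comes back at ester 13, replacing substrate chelation by reagent control.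
- Reagent 10 is added to 8 in THF at -78 °C with no demand on selectivity. This gives the C1-epimeric bromomagnesium (1RS,2R,3S)-3-[(4-methoxybenzyl)oxy]-2-methyl-1-(3,4,5-trimethoxyphenyl)butan-1-olates F1 and, after NH4Cl quench, the (1RS,2S,3S)-3-[(4-methoxybenzyl)oxy]-2-methyl-1-(3,4,5-trimethoxyphenyl)butan-1-ols F2.
- Dess–Martin periodinane with NaHCO3 in CH2Cl2 should convert both epimers into the single ketone (2R,3S)-3-[(4-methoxybenzyl)oxy]-2-methyl-1-(3,4,5-trimethoxyphenyl)butan-1-one F3.
- Corey–Bakshi–Shibata reduction with 2-methyl-CBS-oxazaborolidine, used as whichever enantiomer delivers the (1R)-alcohol, and BH3·SMe2 in THF at -20 °C should give (1R,2S,3S)-3-[(4-methoxybenzyl)oxy]-2-methyl-1-(3,4,5-trimethoxyphenyl)butan-1-ol F4. The catalyst treats the aryl group as the large substituent, and the chosen enantiomer acts in the same sense as the Felkin–Anh preference of the α-methyl ketone. C2 is unchanged in space; only its descriptor changes.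
- Acylation with 11, Et3N and DMAP in CH2Cl2 then gives 13.

Step 1. Bromide from the Grignard reagent may open the epoxide to a bromohydrin, or magnesium halide may isomerise it to butanone, before the slow organocopper attack on a 2,3-disubstituted epoxide; the volatile epoxide and alcohol may also be lost on isolation. The fallback sets out from epoxide 1 and comes back at alcohol 4, replacing the organocopper reagent by an acetylide in a medium free of Lewis-acidic halide.
- LiC≡CH·H2NCH2CH2NH2 in DMSO at room temperature should open 1 with inversion to lithium (2S,3S)-3-methylpent-4-yn-2-olate F5, which gives (2S,3S)-3-methylpent-4-yn-2-ol F6 on aqueous quench.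
- Semi-hydrogenation (H2, 1 atm, Pd on CaCO3 poisoned with Pb(OAc)2, quinoline, pentane) then gives 4.

Step 3. Ozone may attack the electron-rich anisyl ring once the alkene is consumed, and C2 of the aldehyde may epimerise while Ph3PO is being removed. The fallback sets out from alkene 6 and comes back at aldehyde 8, replacing direct ozone cleavage by dihydroxylation and glycol cleavage.
- OsO4 (2 mol%) with N-methylmorpholine N-oxide in acetone–water should give (2RS,3S,4S)-4-[(4-methoxybenzyl)oxy]-3-methylpentane-1,2-diol F7, an isolable and configurationally stable compound.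
- NaIO4 on silica gel in CH2Cl2 at room temperature cleaves it to 8, which needs only filtration before use.

Further compounds
F1 | step 5 | bromomagnesium (1RS,2R,3S)-3-[(4-methoxybenzyl)oxy]-2-methyl-1-(3,4,5-trimethoxyphenyl)butan-1-olate (both C1 epimers) | Br[Mg]OC(c1cc(OC)c(OC)c(OC)c1)[C@H](C)[C@H](C)OCc2ccc(OC)cc2
F2 | step 5 | (1RS,2S,3S)-3-[(4-methoxybenzyl)oxy]-2-methyl-1-(3,4,5-trimethoxyphenyl)butan-1-ol (both C1 epimers) | OC(c1cc(OC)c(OC)c(OC)c1)[C@H](C)[C@H](C)OCc2ccc(OC)cc2
F3 | step 5 | (2R,3S)-3-[(4-methoxybenzyl)oxy]-2-methyl-1-(3,4,5-trimethoxyphenyl)butan-1-one | O=C(c1cc(OC)c(OC)c(OC)c1)[C@H](C)[C@H](C)OCc2ccc(OC)cc2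
F4 | step 5 | (1R,2S,3S)-3-[(4-methoxybenzyl)oxy]-2-methyl-1-(3,4,5-trimethoxyphenyl)butan-1-ol | O[C@@H](c1cc(OC)c(OC)c(OC)c1)[C@H](C)[C@H](C)OCc2ccc(OC)cc2
F5 | step 1 | lithium (2S,3S)-3-methylpent-4-yn-2-olate | C#C[C@H](C)[C@H](C)[O-].[Li+]
F6 | step 1 | (2S,3S)-3-methylpent-4-yn-2-ol | C#C[C@H](C)[C@H](C)O
F7 | step 3 | (2RS,3S,4S)-4-[(4-methoxybenzyl)oxy]-3-methylpentane-1,2-diol (both C2 epimers) | OCC(O)[C@H](C)[C@H](C)OCc1ccc(OC)cc1
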